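**Retrosynthetic overview**
1. Target 16 ⇐ hydroxyl-directed epoxidation of exocyclic alkene 15 ⇐ Lombardo methylenation and α-face dihydroxylation of the trans-fused cycloheptenone 13 (C-6 ester put on before the diol).
2. Cycloheptenone ⇐ intramolecular aldol condensation of keto aldehyde 8 (C-9/C-10 bond).
3. Cyclopentane with quaternary C-1 ⇐ key step: Meinwald 1,2-shift with ring contraction of cyclohexene oxide 7 (C-5 migrates from C-10 to C-1; the epoxide face fixes the trans C-1/C-5 relationship).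
4. Epoxide 7 ⇐ epoxidation, Wacker oxidation and trans-selective i-PrMgCl addition on aldol 3 ⇐ new enantioselective anti-aldol of 4-methylcyclohex-3-enone 1 with crotonaldehyde 2.
5. Ring order: cyclohexene (bought) → contracted to the cyclopentane → cycloheptenone → spiro-oxirane.

Assumption: 4-methylcyclohex-3-en-1-one (1) is taken as a catalogue compound; atom labels C-1 to C-15 follow daucane numbering.

**Route**

Step 1
Reactants: 1 4-methylcyclohex-3-en-1-one; 2 (E)-but-2-enal
Product: 3 (2S)-2-[(1S,2E)-1-hydroxybut-2-en-1-yl]-4-methylcyclohex-3-en-1-one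
Conditions: (S,S)-ProPhenol (10 mol %), Et2Zn (20 mol %), 4 Å MS, THF, −20 °C; 1 in excess (2 equiv)
Reagents that add atoms: none
Why: Proposed new method: a dinuclear zinc–ProPhenol catalyst soft-enolises the doubly activated C-5–H of 1 (allylic and α to the carbonyl, far more acidic than C-3–H) to a zinc dienolate that adds through its α-carbon to the zinc-bound enal in a closed chair transition state, the fixed E-enolate geometry giving the anti (5S,6S) aldol and the chiral pocket the absolute configuration, with 1,2- and not 1,4-attack on the enal; the closest known reactions are the zinc–ProPhenol direct aldol of aryl and alkynyl methyl ketones and the anti-selective direct aldol of cyclohexanone.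

Step 2
Reactants: 3 (2S)-2-[(1S,2E)-1-hydroxybut-2-en-1-yl]-4-methylcyclohex-3-en-1-one
Product: 5 (1R,2S)-4-methyl-1-(propan-2-yl)-1-(triethylsilyloxy)-2-[(1S,2E)-1-(triethylsilyloxy)but-2-en-1-yl]cyclohex-3-ene, via diol 4 (not isolated)
Conditions: i-PrMgCl·LiCl (2.3 equiv), LaCl3·2LiCl (30 mol %), THF, −78 → −40 °C; then Et3SiOTf (2.5 equiv), −78 → 0 °C
Reagents that add atoms: isopropylmagnesium chloride CC(C)[Mg]Cl; triethylsilyl trifluoromethanesulfonate CC[Si](CC)(CC)OS(=O)(=O)C(F)(F)F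
Why: Lanthanum-assisted Grignard 1,2-addition (little enolisation) brings the isopropyl group in by equatorial attack trans to the equatorial C-5 side chain, so the new tertiary carbinol C-4 (R) has its OH cis to that chain, and both magnesium alkoxides are then capped in the same flask by silyl ether formation.

Step 3
Reactants: 5 (1R,2S)-4-methyl-1-(propan-2-yl)-1-(triethylsilyloxy)-2-[(1S,2E)-1-(triethylsilyloxy)but-2-en-1-yl]cyclohex-3-ene
Product: 6 (4S)-4-[(1S,6R)-3-methyl-6-(propan-2-yl)-6-(triethylsilyloxy)cyclohex-2-en-1-yl]-4-(triethylsilyloxy)butan-2-one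
Conditions: Pd(Quinox)Cl2 (5 mol %), AgSbF6 (12 mol %), aq. t-BuOOH (70 %), CH2Cl2, 0 °C → rt
Reagents that add atoms: tert-butyl hydroperoxide CC(C)(C)OO
Why: Wacker-type oxidation of the E-disubstituted alkene puts the carbonyl on C-8, the carbon remote from the inductively withdrawing allylic silyloxy group, while the trisubstituted ring alkene does not react; no stereocentre is formed.

Step 4
Reactants: 6 (4S)-4-[(1S,6R)-3-methyl-6-(propan-2-yl)-6-(triethylsilyloxy)cyclohex-2-en-1-yl]-4-(triethylsilyloxy)butan-2-one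
Product: 7 (4S)-4-[(1R,2S,3R,6S)-6-methyl-3-(propan-2-yl)-3-(triethylsilyloxy)-7-oxabicyclo[4.1.0]heptan-2-yl]-4-(triethylsilyloxy)butan-2-one
Conditions: m-CPBA (1.1 equiv), NaHCO3, CH2Cl2, 0 °C
Reagents that add atoms: 3-chloroperoxybenzoic acid OOC(=O)c1cccc(Cl)c1
Why: Prilezhaev epoxidation of the electron-rich trisubstituted ring alkene takes place on the face opposite the axial C-4 silyloxy group and the C-5 side chain (isopropyl and side chain are equatorial), giving the 1α,10α-epoxide.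

Step 5
Reactants: 7 (4S)-4-[(1R,2S,3R,6S)-6-methyl-3-(propan-2-yl)-3-(triethylsilyloxy)-7-oxabicyclo[4.1.0]heptan-2-yl]-4-(triethylsilyloxy)butan-2-one
Product: 8 (1S,2S,3R)-1-methyl-2-[(1S)-3-oxo-1-(triethylsilyloxy)butyl]-3-(propan-2-yl)-3-(triethylsilyloxy)cyclopentane-1-carbaldehyde
Conditions: MABR [MeAl(OAr)2, Ar = 4-bromo-2,6-di-tert-butylphenyl] (20 mol %), CH2Cl2, −78 → −20 °C
Reagents that add atoms: none
Why: Meinwald rearrangement (semipinacol 1,2-shift) under a bulky aluminium Lewis acid that favours carbon over hydride migration: the C-1–O bond ionises at the tertiary centre and the ring bond C-10–C-5 shifts to C-1 anti to the leaving oxygen with retention at C-5, which contracts the ring and creates quaternary C-1 (S) with its methyl cis to the C-5 side chain and the new formyl group trans, while the silyl ethers block transannular ether formation.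

Step 6
Reactants: 8 (1S,2S,3R)-1-methyl-2-[(1S)-3-oxo-1-(triethylsilyloxy)butyl]-3-(propan-2-yl)-3-(triethylsilyloxy)cyclopentane-1-carbaldehyde
Product: 10 (1R,3aR,8S,8aS)-3a-methyl-1-(propan-2-yl)-1,8-bis(triethylsilyloxy)-2,3,3a,7,8,8a-hexahydroazulen-6(1H)-one, via β-hydroxy ketone 9 (not isolated)
Conditions: NaOMe (0.3 equiv), MeOH, 0 → 25 °C
Reagents that add atoms: none
Why: Intramolecular aldol condensation: the methyl-side enolate (C-9) adds to the non-enolisable aldehyde and closes the trans-fused seven-membered ring (the C-7 enolate would have to form a trans-fused bicyclo[3.3.0]octane), and E1cB loss of water gives the conjugated enone, so no new stereocentre remains.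

Step 7
Reactants: 10 (1R,3aR,8S,8aS)-3a-methyl-1-(propan-2-yl)-1,8-bis(triethylsilyloxy)-2,3,3a,7,8,8a-hexahydroazulen-6(1H)-one
Product: 11 (1R,3aR,8S,8aS)-1,8-dihydroxy-3a-methyl-1-(propan-2-yl)-2,3,3a,7,8,8a-hexahydroazulen-6(1H)-one
Conditions: HF·pyridine, pyridine, THF, 0 °C → rt
Reagents that add atoms: none
Why: Fluoride-induced cleavage of both silyl ethers (deprotection) under buffered conditions that leave the β-hydroxy enone and all stereocentres untouched.

Step 8
Reactants: 11 (1R,3aR,8S,8aS)-1,8-dihydroxy-3a-methyl-1-(propan-2-yl)-2,3,3a,7,8,8a-hexahydroazulen-6(1H)-one; 12 3-methylbutanoyl chloride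
Product: 13 (3R,3aS,4S,8aR)-3-hydroxy-8a-methyl-6-oxo-3-(propan-2-yl)-1,2,3,3a,4,5,6,8a-octahydroazulen-4-yl 3-methylbutanoate
Conditions: pyridine (3 equiv), DMAP (5 mol %), CH2Cl2, 0 °C
Reagents that add atoms: none
Why: DMAP-catalysed acylation with the acid chloride esterifies the only secondary hydroxyl (C-6), the hindered tertiary C-4 hydroxyl staying free.

Step 9
Reactants: 13 (3R,3aS,4S,8aR)-3-hydroxy-8a-methyl-6-oxo-3-(propan-2-yl)-1,2,3,3a,4,5,6,8a-octahydroazulen-4-yl 3-methylbutanoate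
Product: 14 (3R,3aS,4S,7S,8S,8aS)-3,7,8-trihydroxy-8a-methyl-6-oxo-3-(propan-2-yl)decahydroazulen-4-yl 3-methylbutanoate
Conditions: OsO4 (2 mol %), NMO (1.5 equiv), citric acid, t-BuOH/H2O 1:1, rt
Reagents that add atoms: N-methylmorpholine N-oxide C[N+]1([O-])CCOCC1; water O
Why: Upjohn syn-dihydroxylation of the enone C-9=C-10 bond from the α-face, opposite the angular methyl on the neighbouring quaternary C-1, sets the cis-diol (9S,10S).

Step 10
Reactants: 14 (3R,3aS,4S,7S,8S,8aS)-3,7,8-trihydroxy-8a-methyl-6-oxo-3-(propan-2-yl)decahydroazulen-4-yl 3-methylbutanoate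
Product: 15 (3R,3aS,4S,7R,8S,8aS)-3,7,8-trihydroxy-8a-methyl-6-methylidene-3-(propan-2-yl)decahydroazulen-4-yl 3-methylbutanoate
Conditions: Zn, CH2Br2, TiCl4 (Lombardo reagent, pre-formed at 0 °C), THF/CH2Cl2, 0 °C → rt
Reagents that add atoms: dibromomethane BrCBr
Why: Lombardo (Takai-type gem-dizinc/titanium) methylenation turns the ketone into the exocyclic alkene without base, so the ketol does not undergo retro-aldol cleavage or epimerisation and the β-acyloxy group is not eliminated; no stereocentre is formed.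

Step 11
Reactants: 15 (3R,3aS,4S,7R,8S,8aS)-3,7,8-trihydroxy-8a-methyl-6-methylidene-3-(propan-2-yl)decahydroazulen-4-yl 3-methylbutanoate
Product: 16 8α,14-epoxy-4β,9α,10α-trihydroxydaucan-6α-yl 3-methylbutanoate (CNP0307265.1)
Conditions: VO(acac)2 (5 mol %), t-BuOOH (decane, 1.5 equiv), CH2Cl2, 0 °C → rt
Reagents that add atoms: tert-butyl hydroperoxide CC(C)(C)OO
Why: Vanadium-catalysed hydroxyl-directed epoxidation transfers oxygen from the vanadate ester of the allylic C-9 (and homoallylic C-10) hydroxyl to the same α-face of the 1,1-disubstituted alkene, setting the spiro centre C-8 (S).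

**Compound list**
1 | 4-methylcyclohex-3-en-1-one | CC1=CCC(=O)CC1 | starting material
2 | (E)-but-2-enal (crotonaldehyde) | C/C=C/C=O | starting material
3 | (2S)-2-[(1S,2E)-1-hydroxybut-2-en-1-yl]-4-methylcyclohex-3-en-1-one (anti-aldol; C-5 S, C-6 S) | C/C=C/[C@H](O)[C@@H]1C=C(C)CCC1=O | intermediate
4 | (1R,2S)-2-[(1S,2E)-1-hydroxybut-2-en-1-yl]-4-methyl-1-(propan-2-yl)cyclohex-3-en-1-ol (as its magnesium alkoxide, not isolated) | C/C=C/[C@H](O)[C@@H]1C=C(C)CC[C@@]1(O)C(C)C | intermediate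
5 | (1R,2S)-4-methyl-1-(propan-2-yl)-1-(triethylsilyloxy)-2-[(1S,2E)-1-(triethylsilyloxy)but-2-en-1-yl]cyclohex-3-ene | C/C=C/[C@H](O[Si](CC)(CC)CC)[C@@H]1C=C(C)CC[C@@]1(O[Si](CC)(CC)CC)C(C)C | intermediate
6 | (4S)-4-[(1S,6R)-3-methyl-6-(propan-2-yl)-6-(triethylsilyloxy)cyclohex-2-en-1-yl]-4-(triethylsilyloxy)butan-2-one | CC(=O)C[C@H](O[Si](CC)(CC)CC)[C@@H]1C=C(C)CC[C@@]1(O[Si](CC)(CC)CC)C(C)C | intermediate
7 | (4S)-4-[(1R,2S,3R,6S)-6-methyl-3-(propan-2-yl)-3-(triethylsilyloxy)-7-oxabicyclo[4.1.0]heptan-2-yl]-4-(triethylsilyloxy)butan-2-one (epoxide trans to the side chain and to the ring silyloxy group) | CC(=O)C[C@H](O[Si](CC)(CC)CC)[C@@H]1[C@H]2O[C@@]2(C)CC[C@@]1(O[Si](CC)(CC)CC)C(C)C | intermediate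
8 | (1S,2S,3R)-1-methyl-2-[(1S)-3-oxo-1-(triethylsilyloxy)butyl]-3-(propan-2-yl)-3-(triethylsilyloxy)cyclopentane-1-carbaldehyde | O=C[C@@]1(C)CC[C@@](O[Si](CC)(CC)CC)(C(C)C)[C@@H]1[C@H](CC(C)=O)O[Si](CC)(CC)CC | intermediate
9 | (1R,3aS,8S,8aS)-4-hydroxy-3a-methyl-1-(propan-2-yl)-1,8-bis(triethylsilyloxy)octahydroazulen-6(1H)-one, both carbinol (C-4 azulene = C-10 daucane) epimers (not isolated) | O=C1CC(O)[C@@]2(C)CC[C@@](O[Si](CC)(CC)CC)(C(C)C)[C@@H]2[C@@H](O[Si](CC)(CC)CC)C1 | intermediate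
10 | (1R,3aR,8S,8aS)-3a-methyl-1-(propan-2-yl)-1,8-bis(triethylsilyloxy)-2,3,3a,7,8,8a-hexahydroazulen-6(1H)-one | O=C1C=C[C@@]2(C)CC[C@@](O[Si](CC)(CC)CC)(C(C)C)[C@@H]2[C@@H](O[Si](CC)(CC)CC)C1 | intermediate
11 | (1R,3aR,8S,8aS)-1,8-dihydroxy-3a-methyl-1-(propan-2-yl)-2,3,3a,7,8,8a-hexahydroazulen-6(1H)-one | O=C1C=C[C@@]2(C)CC[C@@](O)(C(C)C)[C@@H]2[C@@H](O)C1 | intermediate
12 | 3-methylbutanoyl chloride (isovaleryl chloride) | CC(C)CC(Cl)=O | starting material
13 | (3R,3aS,4S,8aR)-3-hydroxy-8a-methyl-6-oxo-3-(propan-2-yl)-1,2,3,3a,4,5,6,8a-octahydroazulen-4-yl 3-methylbutanoate | O=C1C=C[C@@]2(C)CC[C@@](O)(C(C)C)[C@@H]2[C@@H](OC(=O)CC(C)C)C1 | intermediate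
14 | (3R,3aS,4S,7S,8S,8aS)-3,7,8-trihydroxy-8a-methyl-6-oxo-3-(propan-2-yl)decahydroazulen-4-yl 3-methylbutanoate | O=C1[C@@H](O)[C@@H](O)[C@@]2(C)CC[C@@](O)(C(C)C)[C@@H]2[C@@H](OC(=O)CC(C)C)C1 | intermediate
15 | (3R,3aS,4S,7R,8S,8aS)-3,7,8-trihydroxy-8a-methyl-6-methylidene-3-(propan-2-yl)decahydroazulen-4-yl 3-methylbutanoate | C=C1[C@@H](O)[C@@H](O)[C@@]2(C)CC[C@@](O)(C(C)C)[C@@H]2[C@@H](OC(=O)CC(C)C)C1 | intermediate
16 | 8α,14-epoxy-4β,9α,10α-trihydroxydaucan-6α-yl 3-methylbutanoate (CNP0307265.1; 1S,4R,5S,6S,8S,9S,10S) | CC(C)CC(=O)O[C@H]1C[C@]2(CO2)[C@@H](O)[C@@H](O)[C@@]2(C)CC[C@@](O)(C(C)C)[C@H]12 | target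

**Step count and risks**
Total step count: 11. Longest linear sequence: 11 (1 → 16).

Three steps most likely to fail:

Step 1 (the proposed new aldol; regio- and enantiocontrol are untested, and the product can isomerise or undergo retro-aldol). The fallback sets out from 1 and uses known chemistry. Dicyclohexylboron chloride and Et3N (Et2O, −78 °C) give the E-enol borinate, which adds to 2 to give the racemic anti-aldol, that is 3 together with its mirror image, the (2R,1′R)-aldol F1. Lipase-catalysed acetylation (Pseudomonas cepacia lipase, vinyl acetate, MTBE) converts only the (1′R)-alcohol into the (2R,1′R)-acetate F2. Unreacted 3 is separated, and the route is rejoined at 3.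

Step 6 (seven-membered aldol condensation; β-elimination of the C-6 silyloxy group under base is the main danger). The fallback sets out from 8. Kinetic enolborination of the methyl ketone (Bu2BOTf, i-Pr2NEt, CH2Cl2, −78 °C) and intramolecular boron aldol give the β-hydroxy ketone 9, this time isolated. MsCl and Et3N at 0 °C convert it into the C-10 mesylate F3, which eliminates on warming and rejoins the route at 10.

Step 10 (methylenation of a Lewis-acid- and base-sensitive ketol that carries three free hydroxyls). The fallback sets out from 14. The cis-diol is masked as the 9,10-acetonide F4 (2,2-dimethoxypropane, PPTS, CH2Cl2). Wittig methylenation (Ph3P=CH2, THF, −78 → 0 °C) gives the methylene acetonide F5. Aqueous acetic acid (80 %, 40 °C) removes the acetonide and rejoins the route at 15.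

**Further compounds**
F1 | step 1 | (2R)-2-[(1R,2E)-1-hydroxybut-2-en-1-yl]-4-methylcyclohex-3-en-1-one (enantiomer of 3) | C/C=C/[C@@H](O)[C@H]1C=C(C)CCC1=O
F2 | step 1 | (1R,2E)-1-[(1R)-4-methyl-2-oxocyclohex-3-en-1-yl]but-2-en-1-yl acetate | C/C=C/[C@@H](OC(C)=O)[C@H]1C=C(C)CCC1=O
F3 | step 6 | C-10 methanesulfonate of 9 (both epimers) | O=C1CC(OS(C)(=O)=O)[C@@]2(C)CC[C@@](O[Si](CC)(CC)CC)(C(C)C)[C@@H]2[C@@H](O[Si](CC)(CC)CC)C1
F4 | step 10 | 9,10-O-isopropylidene derivative (acetonide) of 14 | O=C1[C@H]3OC(C)(C)O[C@H]3[C@@]2(C)CC[C@@](O)(C(C)C)[C@@H]2[C@@H](OC(=O)CC(C)C)C1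
F5 | step 10 | 9,10-O-isopropylidene derivative (acetonide) of 15 | C=C1[C@H]3OC(C)(C)O[C@H]3[C@@]2(C)CC[C@@](O)(C(C)C)[C@@H]2[C@@H](OC(=O)CC(C)C)C1
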